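**Retr<br>osynthetic overview**

1. Target 28, a trans-(2S,4R) tetrahydro-1-benzoxepine, comes from fluoride desilylation of angelate 27, made by angeloylation of allylic alcohol 24; 24 comes from oxazaborolidine-controlled reduction of the 5-methylidene-4-ketone 23, which arises by Mannich methylenation at C5 of the C4 ethyl enol ether 20, itself from MeMgBr addition to the C2 ester 19.
2. Structural feature used: in the oxepine ring, C2 carries both the aryl ether oxygen O1 and a carboxyl-derived carbon (the 2-hydroxypropan-2-yl group), followed by C3 and an oxygenated C4. The array O1–C2(CO2H)–C3–C4(OEt)=C5 is the retron of an ester-enolate Claisen shift of an aryloxyacetate.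
3. Key disconnection C2–C3: acid 18 comes from the silyl ketene acetal of the seven-membered lactone 15 (a 1,4-benzodioxepin-3-one with a 1-ethoxyethenyl group on C5). The [3,3] shift breaks C5–O4 and exchanges the lactone ring for an oxepine ring of the same size.
4. Lactone 15 comes from (R)-carbinol 12 (CBS reduction of aryl 1-ethoxyvinyl ketone 11), which comes from aldehyde 7 and lithiated ethyl vinyl ether; 7 comes from salicylaldehyde 5 and methyl bromoacetate; 5 comes from 2,4-dihydroxy-3-methylbenzaldehyde 1 by silylation, Baeyer–Villiger oxidation and ortho-formylation.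
5. Ring order: benzene ring (bought in 1), seven-membered lactone ring (step 8), oxepine ring (step 9, with loss of the lactone ring).

Key step: step 9

Remark (assumption on the chemistry): the two phenols that are free in the target (C7–OH, C9–OH) are carried as triisopropylsilyl ethers, because they must survive carbonate, hydroxide, amide and Grignard bases and resist O-to-O silyl migration; fluoride removes them last.

**Route**

Step 1
Reactants: 1 2,4-dihydroxy-3-methylbenzaldehyde
Product: 2 3-methyl-2,4-bis(triisopropylsilyloxy)benzaldehyde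
Conditions: i-Pr3SiOTf (2.4 equiv), 2,6-lutidine, CH2Cl2, 0 °C to rt
Reagents that add atoms: triisopropylsilyl trifluoromethanesulfonate, CC(C)[Si](C(C)C)(C(C)C)OS(=O)(=O)C(F)(F)F
Why: O-silylation of both phenols, the silyl triflate being reactive enough for the hydrogen-bonded 2-OH flanked by CHO and CH3.

Step 2
Reactants: 2 3-methyl-2,4-bis(triisopropylsilyloxy)benzaldehyde
Product: 4 3-methyl-2,4-bis(triisopropylsilyloxy)phenol, via aryl formate 3 (not isolated)
Conditions: mCPBA, CH2Cl2, 0 °C to rt; then K2CO3 (cat.), MeOH, 0 °C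
Reagents that add atoms: 3-chloroperoxybenzoic acid, O=C(OO)c1cccc(Cl)c1
Why: Baeyer–Villiger (Dakin-type) oxidation in which the electron-rich aryl group migrates in preference to hydrogen, followed by brief methanolysis of the labile aryl formate.

Step 3
Reactants: 4 3-methyl-2,4-bis(triisopropylsilyloxy)phenol
Product: 5 2-hydroxy-4-methyl-3,5-bis(triisopropylsilyloxy)benzaldehyde
Conditions: MgCl2, Et3N, (CH2O)n, THF, reflux
Reagents that add atoms: paraformaldehyde (as formaldehyde), C=O
Why: magnesium phenoxide-directed ortho-formylation (Casnati–Skattebøl) places CHO only ortho to the free OH, and the single free ortho position gives the required 1,2,3,4,5-substitution pattern.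

Step 4
Reactants: 5 2-hydroxy-4-methyl-3,5-bis(triisopropylsilyloxy)benzaldehyde; 6 methyl bromoacetate
Product: 7 methyl 2-[2-formyl-5-methyl-4,6-bis(triisopropylsilyloxy)phenoxy]acetate
Conditions: K2CO3, DMF, rt
Reagents that add atoms: none
Why: Williamson ether synthesis on the aldehyde-conjugated phenoxide, kept at rt so that the aldol closure to a benzofuran does not set in.

Step 5
Reactants: 7 methyl 2-[2-formyl-5-methyl-4,6-bis(triisopropylsilyloxy)phenoxy]acetate; 8 ethyl vinyl ether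
Product: 10 methyl 2-[2-(2-ethoxy-1-hydroxyprop-2-en-1-yl)-5-methyl-4,6-bis(triisopropylsilyloxy)phenoxy]acetate (racemic), via 1-ethoxyvinyllithium 9 (not isolated)
Conditions: 8 (3 equiv), t-BuLi (1.2 equiv), THF, −78 to 0 °C; then added to 7, THF, −78 °C; pH 7 phosphate buffer
Reagents that add atoms: none
Why: 1,2-addition of an α-alkoxyvinyllithium (acyl anion equivalent) to the aldehyde, which at −78 °C with inverse addition should be far faster than attack on or enolisation of the ester.

Step 6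
Reactants: 10 methyl 2-[2-(2-ethoxy-1-hydroxyprop-2-en-1-yl)-5-methyl-4,6-bis(triisopropylsilyloxy)phenoxy]acetate (racemic)
Product: 11 methyl 2-[2-(2-ethoxyprop-2-enoyl)-5-methyl-4,6-bis(triisopropylsilyloxy)phenoxy]acetate
Conditions: Dess–Martin periodinane, pyridine, CH2Cl2, 0 °C to rt
Reagents that add atoms: none
Why: Dess–Martin oxidation of a benzylic, allylic secondary alcohol under buffered, non-acidic conditions that spare the enol ether.

Step 7
Reactants: 11 methyl 2-[2-(2-ethoxyprop-2-enoyl)-5-methyl-4,6-bis(triisopropylsilyloxy)phenoxy]acetate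
Product: 12 methyl 2-{2-[(1R)-2-ethoxy-1-hydroxyprop-2-en-1-yl]-5-methyl-4,6-bis(triisopropylsilyloxy)phenoxy}acetate
Conditions: 2-methyl-CBS-oxazaborolidine (0.3 equiv, one antipode), catecholborane (1.8 equiv), toluene, −78 °C; MeOH; aq. NaHCO3
Reagents that add atoms: none
Why: Corey–Bakshi–Shibata reduction in which the ortho-substituted aryl group is expected to act as the large substituent and the s-cis 1-ethoxyvinyl group as the small one; the catalyst antipode that gives the (R)-carbinol is used (sense and purity to be checked by Mosher ester analysis).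

Step 8
Reactants: 12 methyl 2-{2-[(1R)-2-ethoxy-1-hydroxyprop-2-en-1-yl]-5-methyl-4,6-bis(triisopropylsilyloxy)phenoxy}acetate
Product: 15 (5R)-5-(1-ethoxyethenyl)-8-methyl-7,9-bis(triisopropylsilyloxy)-2H-1,4-benzodioxepin-3(5H)-one, via lithium carboxylate 13 (not isolated), via mixed anhydride 14 (not isolated)
Conditions: LiOH·H2O (1.1 equiv), THF/H2O, 0 °C; evaporation and azeotropic drying (PhMe); 2,4,6-trichlorobenzoyl chloride, Et3N, THF, rt; then slow addition to DMAP, PhMe (2 mM), rt to 40 °C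
Reagents that add atoms: none
Why: saponification of the activated aryloxyacetate and Yamaguchi lactonisation of the carboxylate, which is never acidified so the enol ether survives; the carbinol C–O bond is not touched, so the (R) configuration is retained.

Step 9
Reactants: 15 (5R)-5-(1-ethoxyethenyl)-8-methyl-7,9-bis(triisopropylsilyloxy)-2H-1,4-benzodioxepin-3(5H)-one
Product: 18 (2S)-4-ethoxy-8-methyl-7,9-bis(triisopropylsilyloxy)-2,3-dihydro-1-benzoxepine-2-carboxylic acid, via silyl ketene acetal 16 (not isolated), via trimethylsilyl ester 17 (not isolated)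
Conditions: Me3SiCl/Et3N (premixed, 3 equiv), THF, −78 °C, then LiN(SiMe3)2 (1.5 equiv) added slowly; to rt; solvent exchange to PhMe, 80–100 °C; then THF/H2O, cold citrate buffer (pH 4–5), rapid extraction
Reagents that add atoms: none
Why: Enolisation of the lactone in the presence of Me3SiCl traps the enolate as the cyclic silyl ketene acetal 16 before it can open to a ketene, and on warming its carbon C2 bonds to the terminal CH2 of the 1-ethoxyvinyl group while the benzylic lactone bond C5–O4 breaks in a concerted, suprafacial [3,3]-sigmatropic shift (Ireland–Claisen rearrangement). The closest known reaction type is the ester-enolate Claisen rearrangement of alkenyl-substituted lactone silyl ketene acetals, as in the conversion of 6-alkenyl-1,4-dioxan-2-ones into dihydropyran carboxylic acids. The oxepine ring closes by this C2–C3 bond formation across the lactone: the tether O1–C9a–C5a joins C2 and C5, the 1 and 4 positions of the pericyclic array, so the transition state is a boat of bicyclo[3.2.2] type and the seven-membered lactone is exchanged for a seven-membered cyclic ether. The new stereocentre C2 is controlled by the lactone stereocentre C5, because the tether lets the vinyl group reach only the face of C2 on its own side of the ring, which translates (5R) into (2S). The step needs the concerted path to win over ionisation of the benzylic, allylic C5–O4 bond and over ketene formation; the ring-enforced geometry, the non-polar medium of the thermal stage and the internal silyl chloride quench at −78 °C are meant to secure this. The ring also fixes the new C4=C5 enol ether as the cis ring alkene, and the silyl ester 17 is hydrolysed under weakly acidic buffer so that this enol ether is kept.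

Step 10
Reactants: 18 (2S)-4-ethoxy-8-methyl-7,9-bis(triisopropylsilyloxy)-2,3-dihydro-1-benzoxepine-2-carboxylic acid
Product: 19 methyl (2S)-4-ethoxy-8-methyl-7,9-bis(triisopropylsilyloxy)-2,3-dihydro-1-benzoxepine-2-carboxylate
Conditions: Me3SiCHN2, PhMe/MeOH (4:1), 0 °C (crude acid used at once)
Reagents that add atoms: (trimethylsilyl)diazomethane, C[Si](C)(C)C=[N+]=[N-]
Why: O-methylation of the carboxylic acid by a diazoalkane under neutral conditions, which removes the free acid that would otherwise threaten the enol ether and does not touch C2.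

Step 11
Reactants: 19 methyl (2S)-4-ethoxy-8-methyl-7,9-bis(triisopropylsilyloxy)-2,3-dihydro-1-benzoxepine-2-carboxylate
Product: 20 2-[(2S)-4-ethoxy-8-methyl-7,9-bis(triisopropylsilyloxy)-2,3-dihydro-1-benzoxepin-2-yl]propan-2-ol
Conditions: MeMgBr (4 equiv), THF, −20 to 0 °C; aq. NH4Cl/NH3 buffer (pH 8)
Reagents that add atoms: methylmagnesium bromide, C[Mg]Br
Why: double Grignard addition to the ester gives the tertiary alcohol, with addition expected to outrun enolisation so that C2 is not epimerised, while the enol ether and aryl silyl ethers are inert.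

Step 12
Reactants: 20 2-[(2S)-4-ethoxy-8-methyl-7,9-bis(triisopropylsilyloxy)-2,3-dihydro-1-benzoxepin-2-yl]propan-2-ol
Product: 23 (2S)-2-(2-hydroxypropan-2-yl)-8-methyl-5-methylidene-7,9-bis(triisopropylsilyloxy)-2,3-dihydro-1-benzoxepin-4(5H)-one, via Mannich base 21 (not isolated), via methiodide 22 (not isolated)
Conditions: CH2=NMe2+ I− (1.5 equiv), CH2Cl2, rt; 1 M HCl, THF, 0 °C; aq. NaHCO3; MeI, CH2Cl2, rt; aq. NaHCO3, rt
Reagents that add atoms: N,N-dimethylmethyleneiminium iodide (Eschenmoser's salt), C=[N+](C)C.[I-]; water, O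
Why: Mannich reaction of the enol ether at its only nucleophilic carbon C5 (so the regiochemistry is fixed), hydrolysis of the resulting oxocarbenium ion to the C4 ketone, and elimination of the quaternised amine, which is easy because C5–H is benzylic and α to the ketone and needs only hydrogencarbonate.

Step 13
Reactants: 23 (2S)-2-(2-hydroxypropan-2-yl)-8-methyl-5-methylidene-7,9-bis(triisopropylsilyloxy)-2,3-dihydro-1-benzoxepin-4(5H)-one
Product: 24 (2S,4R)-2-(2-hydroxypropan-2-yl)-8-methyl-5-methylidene-7,9-bis(triisopropylsilyloxy)-2,3,4,5-tetrahydro-1-benzoxepin-4-ol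
Conditions: (S)-2-methyl-CBS-oxazaborolidine (0.5 equiv), catecholborane (3 equiv), toluene, −78 °C; MeOH; aq. NaHCO3
Reagents that add atoms: none
Why: CBS 1,2-reduction of the enone under reagent control, with the aryl-substituted sp2 carbon C5 as the large group and C3H2 as the small one, so that the (S)-catalyst should set C4 as (R), trans to the C2 substituent; the low temperature suppresses uncatalysed conjugate reduction.

Step 14
Reactants: 24 (2S,4R)-2-(2-hydroxypropan-2-yl)-8-methyl-5-methylidene-7,9-bis(triisopropylsilyloxy)-2,3,4,5-tetrahydro-1-benzoxepin-4-ol; 25 angelic acid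
Product: 27 (2S,4R)-2-(2-hydroxypropan-2-yl)-8-methyl-5-methylidene-7,9-bis(triisopropylsilyloxy)-2,3,4,5-tetrahydro-1-benzoxepin-4-yl (Z)-2-methylbut-2-enoate, via angelic mixed anhydride 26 (not isolated)
Conditions: 25, 2,4,6-trichlorobenzoyl chloride, Et3N, PhMe, rt; then 24, PhMe, 75 °C, no nucleophilic catalyst
Reagents that add atoms: none
Why: Yamaguchi-type mixed anhydride esterification, in which the secondary allylic alcohol attacks the less hindered angeloyl carbonyl, the absence of DMAP avoids Z-to-E isomerisation to the tiglate, and the tertiary alcohol is too hindered to be acylated.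

Step 15
Reactants: 27 (2S,4R)-2-(2-hydroxypropan-2-yl)-8-methyl-5-methylidene-7,9-bis(triisopropylsilyloxy)-2,3,4,5-tetrahydro-1-benzoxepin-4-yl (Z)-2-methylbut-2-enoate
Product: 28 (2S,4R)-7,9-dihydroxy-2-(2-hydroxypropan-2-yl)-8-methyl-5-methylidene-2,3,4,5-tetrahydro-1-benzoxepin-4-yl (Z)-2-methylbut-2-enoate (target)
Conditions: Bu4NF (2.5 equiv), AcOH (2.5 equiv), THF, 0 °C, under argon
Reagents that add atoms: none
Why: fluoride cleavage of both aryl silyl ethers, buffered with acetic acid so that the phenols stay protonated and neither the angelate nor the oxidation-prone hydroquinone-type ring is harmed.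

**Compound list**

1 | 2,4-dihydroxy-3-methylbenzaldehyde | Cc1c(O)ccc(C=O)c1O | starting material
2 | 3-methyl-2,4-bis(triisopropylsilyloxy)benzaldehyde | Cc1c(O[Si](C(C)C)(C(C)C)C(C)C)ccc(C=O)c1O[Si](C(C)C)(C(C)C)C(C)C | intermediate
3 | 3-methyl-2,4-bis(triisopropylsilyloxy)phenyl formate | Cc1c(O[Si](C(C)C)(C(C)C)C(C)C)ccc(OC=O)c1O[Si](C(C)C)(C(C)C)C(C)C | intermediate
4 | 3-methyl-2,4-bis(triisopropylsilyloxy)phenol | Cc1c(O[Si](C(C)C)(C(C)C)C(C)C)ccc(O)c1O[Si](C(C)C)(C(C)C)C(C)C | intermediate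
5 | 2-hydroxy-4-methyl-3,5-bis(triisopropylsilyloxy)benzaldehyde | Cc1c(O[Si](C(C)C)(C(C)C)C(C)C)cc(C=O)c(O)c1O[Si](C(C)C)(C(C)C)C(C)C | intermediate
6 | methyl bromoacetate | COC(=O)CBr | starting material
7 | methyl 2-[2-formyl-5-methyl-4,6-bis(triisopropylsilyloxy)phenoxy]acetate | Cc1c(O[Si](C(C)C)(C(C)C)C(C)C)cc(C=O)c(OCC(=O)OC)c1O[Si](C(C)C)(C(C)C)C(C)C | intermediate
8 | ethyl vinyl ether | C=COCC | starting material
9 | 1-ethoxyvinyllithium | [Li]C(=C)OCC | intermediate
10 | methyl 2-[2-(2-ethoxy-1-hydroxyprop-2-en-1-yl)-5-methyl-4,6-bis(triisopropylsilyloxy)phenoxy]acetate (racemic) | Cc1c(O[Si](C(C)C)(C(C)C)C(C)C)cc(C(O)C(=C)OCC)c(OCC(=O)OC)c1O[Si](C(C)C)(C(C)C)C(C)C | intermediate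
11 | methyl 2-[2-(2-ethoxyprop-2-enoyl)-5-methyl-4,6-bis(triisopropylsilyloxy)phenoxy]acetate | Cc1c(O[Si](C(C)C)(C(C)C)C(C)C)cc(C(=O)C(=C)OCC)c(OCC(=O)OC)c1O[Si](C(C)C)(C(C)C)C(C)C | intermediate
12 | methyl 2-{2-[(1R)-2-ethoxy-1-hydroxyprop-2-en-1-yl]-5-methyl-4,6-bis(triisopropylsilyloxy)phenoxy}acetate | C=C(OCC)[C@H](O)c1cc(O[Si](C(C)C)(C(C)C)C(C)C)c(C)c(O[Si](C(C)C)(C(C)C)C(C)C)c1OCC(=O)OC | intermediate
13 | lithium 2-{2-[(1R)-2-ethoxy-1-hydroxyprop-2-en-1-yl]-5-methyl-4,6-bis(triisopropylsilyloxy)phenoxy}acetate | C=C(OCC)[C@H](O)c1cc(O[Si](C(C)C)(C(C)C)C(C)C)c(C)c(O[Si](C(C)C)(C(C)C)C(C)C)c1OCC(=O)[O-].[Li+] | intermediate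
14 | 2-{2-[(1R)-2-ethoxy-1-hydroxyprop-2-en-1-yl]-5-methyl-4,6-bis(triisopropylsilyloxy)phenoxy}acetic 2,4,6-trichlorobenzoic anhydride | C=C(OCC)[C@H](O)c1cc(O[Si](C(C)C)(C(C)C)C(C)C)c(C)c(O[Si](C(C)C)(C(C)C)C(C)C)c1OCC(=O)OC(=O)c1c(Cl)cc(Cl)cc1Cl | intermediate
15 | (5R)-5-(1-ethoxyethenyl)-8-methyl-7,9-bis(triisopropylsilyloxy)-2H-1,4-benzodioxepin-3(5H)-one | C=C(OCC)[C@@H]1OC(=O)COc2c(O[Si](C(C)C)(C(C)C)C(C)C)c(C)c(O[Si](C(C)C)(C(C)C)C(C)C)cc12 | intermediate
16 | (5R)-5-(1-ethoxyethenyl)-8-methyl-7,9-bis(triisopropylsilyloxy)-3-(trimethylsilyloxy)-5H-1,4-benzodioxepine | C=C(OCC)[C@@H]1OC(O[Si](C)(C)C)=COc2c(O[Si](C(C)C)(C(C)C)C(C)C)c(C)c(O[Si](C(C)C)(C(C)C)C(C)C)cc12 | intermediate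
17 | trimethylsilyl (2S)-4-ethoxy-8-methyl-7,9-bis(triisopropylsilyloxy)-2,3-dihydro-1-benzoxepine-2-carboxylate | C[Si](C)(C)OC(=O)[C@@H]1CC(OCC)=Cc2cc(O[Si](C(C)C)(C(C)C)C(C)C)c(C)c(O[Si](C(C)C)(C(C)C)C(C)C)c2O1 | intermediate
18 | (2S)-4-ethoxy-8-methyl-7,9-bis(triisopropylsilyloxy)-2,3-dihydro-1-benzoxepine-2-carboxylic acid | OC(=O)[C@@H]1CC(OCC)=Cc2cc(O[Si](C(C)C)(C(C)C)C(C)C)c(C)c(O[Si](C(C)C)(C(C)C)C(C)C)c2O1 | intermediate
19 | methyl (2S)-4-ethoxy-8-methyl-7,9-bis(triisopropylsilyloxy)-2,3-dihydro-1-benzoxepine-2-carboxylate | COC(=O)[C@@H]1CC(OCC)=Cc2cc(O[Si](C(C)C)(C(C)C)C(C)C)c(C)c(O[Si](C(C)C)(C(C)C)C(C)C)c2O1 | intermediate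
20 | 2-[(2S)-4-ethoxy-8-methyl-7,9-bis(triisopropylsilyloxy)-2,3-dihydro-1-benzoxepin-2-yl]propan-2-ol | CC(C)(O)[C@@H]1CC(OCC)=Cc2cc(O[Si](C(C)C)(C(C)C)C(C)C)c(C)c(O[Si](C(C)C)(C(C)C)C(C)C)c2O1 | intermediate
21 | (2S)-5-[(dimethylamino)methyl]-2-(2-hydroxypropan-2-yl)-8-methyl-7,9-bis(triisopropylsilyloxy)-2,3-dihydro-1-benzoxepin-4(5H)-one (C5 epimers) | CC(C)(O)[C@@H]1CC(=O)C(CN(C)C)c2cc(O[Si](C(C)C)(C(C)C)C(C)C)c(C)c(O[Si](C(C)C)(C(C)C)C(C)C)c2O1 | intermediate
22 | N,N,N-trimethylammonium iodide of 21 | CC(C)(O)[C@@H]1CC(=O)C(C[N+](C)(C)C)c2cc(O[Si](C(C)C)(C(C)C)C(C)C)c(C)c(O[Si](C(C)C)(C(C)C)C(C)C)c2O1.[I-] | intermediate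
23 | (2S)-2-(2-hydroxypropan-2-yl)-8-methyl-5-methylidene-7,9-bis(triisopropylsilyloxy)-2,3-dihydro-1-benzoxepin-4(5H)-one | CC(C)(O)[C@@H]1CC(=O)C(=C)c2cc(O[Si](C(C)C)(C(C)C)C(C)C)c(C)c(O[Si](C(C)C)(C(C)C)C(C)C)c2O1 | intermediate
24 | (2S,4R)-2-(2-hydroxypropan-2-yl)-8-methyl-5-methylidene-7,9-bis(triisopropylsilyloxy)-2,3,4,5-tetrahydro-1-benzoxepin-4-ol | CC(C)(O)[C@@H]1C[C@@H](O)C(=C)c2cc(O[Si](C(C)C)(C(C)C)C(C)C)c(C)c(O[Si](C(C)C)(C(C)C)C(C)C)c2O1 | intermediate
25 | angelic acid, (Z)-2-methylbut-2-enoic acid | C/C=C(/C)C(=O)O | starting material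
26 | (Z)-2-methylbut-2-enoic 2,4,6-trichlorobenzoic anhydride | C/C=C(/C)C(=O)OC(=O)c1c(Cl)cc(Cl)cc1Cl | intermediate
27 | (2S,4R)-2-(2-hydroxypropan-2-yl)-8-methyl-5-methylidene-7,9-bis(triisopropylsilyloxy)-2,3,4,5-tetrahydro-1-benzoxepin-4-yl (Z)-2-methylbut-2-enoate | CC(C)(O)[C@@H]1C[C@@H](OC(=O)/C(C)=C\C)C(=C)c2cc(O[Si](C(C)C)(C(C)C)C(C)C)c(C)c(O[Si](C(C)C)(C(C)C)C(C)C)c2O1 | intermediate
28 | (2S,4R)-7,9-dihydroxy-2-(2-hydroxypropan-2-yl)-8-methyl-5-methylidene-2,3,4,5-tetrahydro-1-benzoxepin-4-yl (Z)-2-methylbut-2-enoate | C=C1c2cc(O)c(C)c(O)c2O[C@H](C(C)(C)O)C[C@H]1OC(=O)/C(C)=C\C | target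

Total step count: 15. Longest linear sequence: 15 steps (from 1; compounds 6, 8 and 25 are bought).

**Steps most likely to fail**

1. Step 9 (Ireland–Claisen shift of the lactone). The shift must pass through a boat transition state and carries a donor on the central carbon of the allyl unit, both of which slow it. Heating may then allow ionisation of the benzylic C5–O4 bond with loss of chirality transfer, or opening of the enolate to a ketene.
Fallback, leaving the pericyclic step, from 5 back to 19. Wittig methylenation of 5 (Ph3P=CH2 in excess, from Ph3PCH3Br and KN(SiMe3)2, THF) should give 2-ethenyl-5-methyl-4,6-bis(triisopropylsilyloxy)phenol F1. O-Alkylation with (4R)-4-benzyl-3-(bromoacetyl)-1,3-oxazolidin-2-one (K2CO3, acetone) should give the N-(aryloxyacetyl)oxazolidinone F2. Evans alkylation of its sodium enolate (NaN(SiMe3)2, THF, −78 °C) with 3-bromo-2-ethoxyprop-1-ene should set C2 as (S) in the 4-ethoxypent-4-enoyl imide F3. Ring-closing metathesis of the styrene with the enol ether (second-generation Grubbs catalyst, PhMe, 80 °C) should close the oxepine ring to the benzoxepine imide F4. Methanolysis (MeOMgBr, MeOH/CH2Cl2, 0 °C) removes the auxiliary and returns to the route at 19.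

2. Step 7 (enantioselective reduction of 11). Both ketone substituents are sp2 groups, so the catalyst may discriminate poorly between the two faces, and the enantiomeric purity of 12 passes directly into C2.
Fallback, replacing asymmetric reduction by resolution, from 10 back to 12. Lipase-catalysed acetylation of racemic 10 (Amano lipase PS or Candida antarctica lipase B, vinyl acetate, t-BuOMe, 30 °C) should acylate the (S)-enantiomer, as expected from the Kazlauskas rule with the aryl group as the large substituent, to give methyl 2-{2-[(1S)-1-acetoxy-2-ethoxyprop-2-en-1-yl]-5-methyl-4,6-bis(triisopropylsilyloxy)phenoxy}acetate F5. The unreacted (R)-alcohol is 12, separated by chromatography.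

3. Step 13 (reduction of enone 23). The intrinsic facial bias of the seven-membered ring may oppose the catalyst and lead to the cis alcohol, and conjugate reduction of the s-cis enone may compete.
Fallback, replacing facial control by inversion, from 23 back to 24. Luche reduction (NaBH4, CeCl3·7H2O, MeOH, −78 °C) should give, under substrate control, the cis alcohol (2S,4S)-2-(2-hydroxypropan-2-yl)-8-methyl-5-methylidene-7,9-bis(triisopropylsilyloxy)-2,3,4,5-tetrahydro-1-benzoxepin-4-ol F6. Mitsunobu inversion (4-nitrobenzoic acid, PPh3, diisopropyl azodicarboxylate, THF, 0 °C) should give the (2S,4R)-4-nitrobenzoate F7; allylic transposition is the side path to watch. Brief methanolysis (K2CO3, MeOH, 0 °C) gives 24.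

**Further compounds**

F1 | step 9 | 2-ethenyl-5-methyl-4,6-bis(triisopropylsilyloxy)phenol | C=Cc1cc(O[Si](C(C)C)(C(C)C)C(C)C)c(C)c(O[Si](C(C)C)(C(C)C)C(C)C)c1O
F2 | step 9 | (4R)-4-benzyl-3-{2-[2-ethenyl-5-methyl-4,6-bis(triisopropylsilyloxy)phenoxy]acetyl}-1,3-oxazolidin-2-one | C=Cc1cc(O[Si](C(C)C)(C(C)C)C(C)C)c(C)c(O[Si](C(C)C)(C(C)C)C(C)C)c1OCC(=O)N2C(=O)OC[C@H]2Cc2ccccc2
F3 | step 9 | (4R)-4-benzyl-3-{(2S)-2-[2-ethenyl-5-methyl-4,6-bis(triisopropylsilyloxy)phenoxy]-4-ethoxypent-4-enoyl}-1,3-oxazolidin-2-one | C=Cc1cc(O[Si](C(C)C)(C(C)C)C(C)C)c(C)c(O[Si](C(C)C)(C(C)C)C(C)C)c1O[C@@H](CC(=C)OCC)C(=O)N2C(=O)OC[C@H]2Cc2ccccc2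
F4 | step 9 | (4R)-4-benzyl-3-[(2S)-4-ethoxy-8-methyl-7,9-bis(triisopropylsilyloxy)-2,3-dihydro-1-benzoxepine-2-carbonyl]-1,3-oxazolidin-2-one | CCOC1=Cc2cc(O[Si](C(C)C)(C(C)C)C(C)C)c(C)c(O[Si](C(C)C)(C(C)C)C(C)C)c2O[C@@H](C1)C(=O)N3C(=O)OC[C@H]3Cc3ccccc3
F5 | step 7 | methyl 2-{2-[(1S)-1-acetoxy-2-ethoxyprop-2-en-1-yl]-5-methyl-4,6-bis(triisopropylsilyloxy)phenoxy}acetate | C=C(OCC)[C@@H](OC(C)=O)c1cc(O[Si](C(C)C)(C(C)C)C(C)C)c(C)c(O[Si](C(C)C)(C(C)C)C(C)C)c1OCC(=O)OC
F6 | step 13 | (2S,4S)-2-(2-hydroxypropan-2-yl)-8-methyl-5-methylidene-7,9-bis(triisopropylsilyloxy)-2,3,4,5-tetrahydro-1-benzoxepin-4-ol | CC(C)(O)[C@@H]1C[C@H](O)C(=C)c2cc(O[Si](C(C)C)(C(C)C)C(C)C)c(C)c(O[Si](C(C)C)(C(C)C)C(C)C)c2O1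
F7 | step 13 | (2S,4R)-2-(2-hydroxypropan-2-yl)-8-methyl-5-methylidene-7,9-bis(triisopropylsilyloxy)-2,3,4,5-tetrahydro-1-benzoxepin-4-yl 4-nitrobenzoate | CC(C)(O)[C@@H]1C[C@@H](OC(=O)c3ccc(cc3)[N+](=O)[O-])C(=C)c2cc(O[Si](C(C)C)(C(C)C)C(C)C)c(C)c(O[Si](C(C)C)(C(C)C)C(C)C)c2O1
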